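## Structural features

Amaurone B is built from three units joined in a line: a 2-methoxy-3,5-dimethyl-4H-pyran-4-one (O1, C2–C6), an all-(E) triene C7–C12 with methyls on C7 and C11, and a cyclohexane C13–C18 in which every ring carbon is a stereocentre. Taking the face of the C12 chain on C13 as β, the methyls on C14, C15 and C17 are also β, and the four oxygens (tertiary OH on C15 and C17, acetates on C16 and C18) are all α. C15–C18 therefore form an all-cis tetraol pattern in which two fully substituted carbinol carbons flank C16. The fragile parts are the triene–pyranone (light, acid, strong nucleophiles), the secondary acetates next to free tertiary hydroxyls (base), and any C12 carbonyl intermediate with an oxygen on C18 (β-elimination, epimerisation at C13). The chain is routine olefination; the real difficulty is the six contiguous ring centres, two of them tetrasubstituted. Ring C13–C18 has the substitution pattern of an endo [4+2] adduct: C14–C15–C16–C17 is a diene with two outside methyls and an oxygen on C16, and C13–C18 is an (E)-two-carbon unit whose substituents (the C12 carbon and the C18 oxygen) are trans. In the key step boron stands in for the C18 oxygen, and the C15=C16 enol ether left by the cycloaddition is the handle for the oxygens on C15, C16 and C17. Of the four centres the cycloaddition creates, C13, C14 and C18 are carried to the target; C17 is later flattened and rebuilt, but together with C14 it first steers the oxidation at C15.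

## Logic of the disconnections

33 to 32: the two acyl C–O bonds on O16 and O18 are cut. Acetates beside free tertiary hydroxyls would not survive the basic chain-building steps, so they go on last. This leaves a ring with four like hydroxyls. The forward acylation must take the two secondary hydroxyls and leave the two tertiary ones.

32 to 31: the four hydroxyls are paired as two isopropylidene acetals (O15/O16 and O17/O18). The cis-1,2 pairs allow all four to be masked in one operation, giving an intermediate with no acidic proton on the ring. The acetal cleavage must spare the triene and the pyranone.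

31 to 23 and 28: C7=C8 is cut. The pyranone then enters intact, as a cheap nucleophile, and the light-sensitive triene–pyranone exists only for the last three steps. The forward step needs 1,2-addition to the aldehyde and elimination to the (7E)-alkene.

23 to 21 (with 22), then 21 to 19 (with 20): C9=C10 and C11=C12 are cut in turn, each to an aldehyde and a carbonyl-stabilised phosphorus ylide. The chain shrinks to a C12 aldehyde on the ring. Both olefinations must be (E)-selective, must not epimerise C13 and must not run on to a longer polyenal.

19 to 18 to 17: C12 is returned to the ester level and the acetal C–O bonds are removed. The ester is the group that comes out of the cycloaddition, so no carbon is added or lost. The forward reduction must stop at the aldehyde.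

17 to 15: the C16–O and C17–O bonds are cut together. They are cis to each other and to the oxygens on C15 and C18, which is the retron of a syn-dihydroxylation. Two stereocentres disappear, leaving an alkene flanked by two allylic hydroxyls. The oxidant must be delivered from the hydroxyl-bearing face, against its intrinsic preference.

15 to 14 to 12 to 11: the O15–Si bond is restored, C18–O becomes C18–B, and C16–H becomes C16–O (enol triflate, then ketone). Boron is the oxygen surrogate that a cycloaddition tolerates, and the ketone is what an enol-ether oxidation leaves behind. The B-to-O exchange must go with retention. Enolisation can only go toward C17 because C15 is quaternary, and the C17 centre is given up there.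

11 to 9: the C15–O bond is cut (α-oxygenation of an enol ether). This returns to the cyclohexene enol ether with the double bond at C15=C16. The oxidant must approach anti to the C14 and C17 methyls.

9 to 5 and 8: C13–C14 and C17–C18 are cut, the [4+2] retron of a cyclohexene. The ring and four stereocentres vanish, leaving two achiral, acyclic partners. The forward step must give one regiochemistry, the endo adduct and one enantioface.

5 to 4 to 1 and 2: the O–Si bond, then the C=C bond of the enone (aldol condensation). Both starting materials are bulk chemicals. The enol ether must form on the ethyl side with (Z)-geometry so that both terminal methyls of the diene are "outside".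

8 to 6 and 7: the C–B bond. A syn addition of boron and hydrogen across the alkyne is needed, with boron on the β-carbon.

28 to 27 to 24 and 25: the O–CH3 bond, then O1–C2 and C5–C6 of the pyranone. The heterocycle reduces to a β-keto ester and a propionyl donor. Acylation must occur at the γ-carbon of the dianion, and methylation at the ring carbonyl oxygen.

## Other disconnections considered

Alternative 1: The cut is C15–O and C18–O together. In the forward direction, photosensitised singlet oxygen adds in a [4+2] sense across C15 and C18 of the cyclohexa-1,3-diene A2 to give the bicyclic endoperoxide A1. O–O reduction would then unveil a cis-1,4-diol with the C16=C17 alkene between the carbinols, the silyl-ether counterpart of 15, ready for the same directed dihydroxylation.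
- In favour: two C–O bonds and their cis relation are made in one step from oxygen and light, and the C13 and C14 substituents on one face of A2 should send the reagent to the other.
- Better than the chosen plan: it reaches the oxidation pattern of 15 in two operations from A2, where the chosen plan needs four (steps 5–8) from 9.
- Against: it presupposes A2 with C13 and C14 already set and says nothing about how. A2 offers singlet oxygen several ene pathways at its methyl-bearing alkenes. A2 can also isomerise or aromatise, and A1 has a C18–H that invites base-induced Kornblum–DeLaMare rearrangement to a hydroxy enone.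
- Comparison: both key steps are suprafacial [4+2] additions. The chosen one forms the two C–C bonds, the carbocycle and the C13/C14 centres; the alternative only decorates a ring that must come from elsewhere, most naturally from an adduct like 9. The two are complementary: if A2 were available in about as many steps as 9, the alternative would save roughly two steps.

Alternative 2: The cut is C13–C18. In the forward direction LiN(SiMe3)2 removes the γ-proton (C13) of the acyclic enoate A4, and the γ-carbon of the dienolate adds to the C18 aldehyde to give A3.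
- In favour: six-membered closure through the γ-carbon should beat α-attack, which would need an eight-membered ring.
- Equal or better on the chain: A3 already carries C11=C12 and the C10 ester, so one olefination is saved.
- Against: the whole stereochemical burden of C14–C17, including both tertiary carbinols, moves to an acyclic precursor and must be set one centre at a time. The two new centres (C13, C18, trans required) rest on substrate control in a transition state crowded by three silyl ethers. The aldol is reversible, and the enoate geometry passes through a dienolate.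
- Comparison: the chosen plan sets four ring centres in one catalytic, stereospecific, concerted step from achiral partners; here two centres are set in a stepwise, reversible ionic step. A4 would need well over ten steps, so the alternative is longer overall.

Alternative 3: The cut is C5–C6 and O1–C2 of the pyranone. In the forward direction the dianion of 24 is acylated by the trienoyl imidazolide A6, and DBU lactonisation gives the 4-hydroxy-2-pyranone A5, to be O-methylated afterwards. The carbon acylated is the γ-carbon, C4 of 24, which becomes C5 of the pyranone.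
- In favour: it is the same dependable ring synthesis as steps 14 and 15.
- Equal or better on geometry: C7=C8 would come from ylide chemistry, not from an aldol–elimination, so the (7E) geometry is easier to control.
- Against: a strongly basic dianion meets a trienoyl electrophile open to conjugate addition and deprotonation. The heterocycle is built and methylated on the most valuable intermediate, where the 2-methoxy-4-pyranone must be separated from its 4-methoxy-2-pyranone isomer. The main line is longer, and four silyl ethers must be carried.
- Comparison: this alternative does not address the ring and is compatible with the same cycloaddition; on the core the two plans are equal. The chosen plan does the identical pyranone chemistry off-line on cheap material, which is more convergent.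

Key step: step 4

Assumption: the catalyst antipode is chosen by analogy with additions of simple acrylate esters to 1,3-dienes under this oxazaborolidinium ion, which should make C13 of the adduct (S). Both antipodes are available, and the other would be used unchanged if the first adduct proved enantiomeric.

Face convention in the names: β is the face of the carbon substituent on C13, α the opposite face; locants C7–C18 follow the target.

## Route

Step 1
Reactants: 1 3-pentanone; 2 acetaldehyde
Product: 4 (E)-4-methylhex-4-en-3-one, via 5-hydroxy-4-methylhexan-3-one 3 (not isolated)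
Conditions: 1 (3 equiv), aq. KOH (cat.), 0–10 °C; neutralise; p-TsOH (cat.), toluene, reflux with removal of water; distil
Reagents that add atoms: none
Why: Crossed aldol addition of the symmetrical ketone to the more electrophilic aldehyde, then acid-catalysed dehydration (aldol condensation); the trisubstituted enone should form as the more stable (E)-isomer, and the excess of 1 suppresses self-condensation of 2.

Step 2
Reactants: 4 (E)-4-methylhex-4-en-3-one
Product: 5 (2Z,4E)-3-(tert-butyldimethylsilyloxy)-4-methylhexa-2,4-diene
Conditions: TBSOTf (1.1 equiv), Et3N (1.5 equiv), CH2Cl2, 0 °C to rt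
Reagents that add atoms: tert-butyldimethylsilyl trifluoromethanesulfonate, CC(C)(C)[Si](C)(C)OS(=O)(=O)C(F)(F)F
Why: Soft enolisation on the ethyl side (silyl triflate and amine) gives the cross-conjugated 2-siloxy diene; the (Z)-enol ether is favoured because it avoids allylic strain between the new vinylic methyl and the C4 substituent, so both terminal methyls are "outside" in the s-cis diene.

Step 3
Reactants: 6 methyl propiolate; 7 bis(pinacolato)diboron
Product: 8 methyl (E)-3-(4,4,5,5-tetramethyl-1,3,2-dioxaborolan-2-yl)prop-2-enoate
Conditions: CuCl (3 mol %), NaOt-Bu (6 mol %), 4,5-bis(diphenylphosphino)-9,9-dimethylxanthene (3 mol %), 7 (1.05 equiv), MeOH (2 equiv), THF, rt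
Reagents that add atoms: none
Why: Copper-catalysed formal hydroboration: a Cu–Bpin species adds syn across the alkyne with boron on the β-carbon, and methanol protonates the C–Cu bond with retention, so boron and ester should end trans.

Step 4
Reactants: 5 (2Z,4E)-3-(tert-butyldimethylsilyloxy)-4-methylhexa-2,4-diene; 8 methyl (E)-3-(4,4,5,5-tetramethyl-1,3,2-dioxaborolan-2-yl)prop-2-enoate
Product: 9 methyl (1S,2S,5R,6R)-4-(tert-butyldimethylsilyloxy)-2,3,5-trimethyl-6-(4,4,5,5-tetramethyl-1,3,2-dioxaborolan-2-yl)cyclohex-3-ene-1-carboxylate (13β-CO2Me, 14β-Me, 17β-Me, 18α-Bpin)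
Conditions: (R)-3,3-diphenyl-1-(o-tolyl)tetrahydro-1H,3H-pyrrolo[1,2-c][1,3,2]oxazaborole (20 mol %), Tf2NH (18 mol %), CH2Cl2, −78 °C; 8, then 5 (1.5 equiv), −78 to −40 °C
Reagents that add atoms: none
Why: The protonated oxazaborolidine binds the ester carbonyl of 8 and lowers its LUMO, and the 2-siloxy diene 5 adds in a concerted, asynchronous, suprafacial–suprafacial [4+2] cycloaddition in which C17–C18 bonding runs ahead of C13–C14; the six-membered ring closes in this single step. The closest known reaction type is the oxazaborolidinium-catalysed Diels–Alder addition of 2-silyloxy dienes to acrylate esters, together with the use of alkenyl boronates as dienophiles. The siloxy group on C16 puts the largest HOMO coefficient on C17, which therefore bonds to the ester β-carbon C18, while C14 bonds to the α-carbon C13. The (E)-geometry of 8 is carried over as the trans relation of the C13 ester and the C18 boron, and the two outside methyls of the (2Z,4E)-diene end cis to each other on C14 and C17. Endo approach of the catalyst-bound ester places it cis to both methyls. The absolute configuration of all four centres comes from the catalyst, whose aryl groups shield one face of the bound s-trans acrylate. The step needs one regiochemistry, endo selectivity, one enantioface and no leakage into a stepwise Mukaiyama–Michael path; the siloxy group, the carbonyl-bound catalyst, and the low temperature with a robust tert-butyldimethylsilyl enol ether are what should secure them.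

Step 5
Reactants: 9 the cycloadduct
Product: 11 methyl 3-(tert-butyldimethylsilyloxy)-2,3,5-trimethyl-4-oxo-6-(pinacolboryl)cyclohexane-1-carboxylate (15β-Me, 15α-OTBS; C13, C14, C17, C18 as in 9), via silyloxy epoxide 10 (not isolated)
Conditions: mCPBA (1.05 equiv), NaHCO3, CH2Cl2, −20 to 0 °C
Reagents that add atoms: 3-chloroperoxybenzoic acid, O=C(OO)c1cccc(Cl)c1
Why: Rubottom oxidation: the peracid should epoxidise the electron-rich enol ether on the face opposite the two allylic methyls (one is pseudoaxial in either half-chair), and the silyloxy epoxide opens to the oxocarbenium ion and collapses by 1,4-silyl shift, placing the C15 oxygen α. The secondary alkyl pinacol boronate reacts with peracid far more slowly than the tetrasubstituted enol ether.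

Step 6
Reactants: 11 the α-silyloxy ketone
Product: 12 methyl 3-(tert-butyldimethylsilyloxy)-2,3,5-trimethyl-6-(pinacolboryl)-4-(trifluoromethanesulfonyloxy)cyclohex-4-ene-1-carboxylate
Conditions: KN(SiMe3)2 (1.1 equiv), THF, −78 °C; PhNTf2 (1.2 equiv), −78 to 0 °C
Reagents that add atoms: N-phenylbis(trifluoromethanesulfonimide), O=S(=O)(N(c1ccccc1)S(=O)(=O)C(F)(F)F)C(F)(F)F
Why: C15 is quaternary, so the ketone can enolise only toward C17, and O-sulfonylation of the potassium enolate gives the enol triflate; the ester α-proton is several pK units less acidic and should be left alone at −78 °C. The C17 centre from step 4 is deliberately given up here and rebuilt in step 9.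

Step 7
Reactants: 12 the enol triflate
Product: 14 methyl 3-(tert-butyldimethylsilyloxy)-6-hydroxy-2,3,5-trimethylcyclohex-4-ene-1-carboxylate (15α-OTBS, 18α-OH), via allylboronate 13 (not isolated)
Conditions: Pd(PPh3)4 (5 mol %), LiCl (3 equiv), Bu3SnH (1.3 equiv), THF, rt; then H2O, NaBO3·4H2O (5 equiv), rt
Reagents that add atoms: sodium perborate tetrahydrate (peroxoborate dianion shown), [Na+].[Na+].O[B-]1(O)OO[B-](O)(O)OO1
Why: Zerovalent palladium inserts into the C–O bond of the triflate, hydride is passed from tin, and reductive elimination leaves the C16=C17 alkene. The allylic boronate is oxidised in the same flask, the 1,2-shift from boron to oxygen going with retention at C18 and without allylic transposition.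

Step 8
Reactants: 14 the allylic alcohol
Product: 15 methyl 3,6-dihydroxy-2,3,5-trimethylcyclohex-4-ene-1-carboxylate (15α-OH, 18α-OH)
Conditions: Bu4NF (2 equiv), THF, 0 °C to rt
Reagents that add atoms: none
Why: Fluoride cleaves the tertiary silyl ether while the molecule is still robust, so that no hindered silyl ether has to be removed from the polyene later and both allylic hydroxyls are free to direct the next step. Lactonisation is not possible because every hydroxyl is trans to the ester.

Step 9
Reactants: 15 the ene-diol
Product: 17 methyl 3,4,5,6-tetrahydroxy-2,3,5-trimethylcyclohexane-1-carboxylate (15α, 16α, 17α, 18α hydroxyls; 14β, 15β, 17β methyls), via osmate ester 16 (not isolated)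
Conditions: OsO4 (1.05 equiv), TMEDA (1.1 equiv), CH2Cl2, −78 °C; then sat. aq. Na2SO3, THF, 40 °C
Reagents that add atoms: osmium tetroxide, O=[Os](=O)(=O)=O
Why: Hydrogen-bond-directed syn-dihydroxylation: the OsO4–diamine complex is held by the two allylic hydroxyls on the α face and should add to C16=C17 from that face, setting C16 and C17 in one step and giving the all-cis tetraol. Without the diamine, addition anti to the allylic oxygens would be expected.

Step 10
Reactants: 17 the tetraol ester
Product: 18 methyl 15,16:17,18-di-O-isopropylidene tetraol ester (two cis-fused dioxolanes on the α face)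
Conditions: Me2C(OMe)2 (10 equiv), camphorsulfonic acid (0.1 equiv), acetone, rt
Reagents that add atoms: 2,2-dimethoxypropane, COC(C)(C)OC
Why: Acid-catalysed acetal exchange under equilibrating conditions; pairing O15/O16 and O17/O18 is the only arrangement that caps all four hydroxyls, so the bis-acetonide should be the thermodynamic product.

Step 11
Reactants: 18 the bis-acetonide ester
Product: 19 the corresponding C12 aldehyde (15,16:17,18-di-O-isopropylidene)
Conditions: i-Bu2AlH (1.2 equiv), CH2Cl2, −78 °C; MeOH, then aq. potassium sodium tartrate
Reagents that add atoms: none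
Why: Partial reduction of the ester: the aluminium hemiacetal is stable at −78 °C, helped by chelation to the acetal oxygen on C18, and releases the aldehyde only on work-up, so C13 sees neither acid nor base.

Step 12
Reactants: 19 the aldehyde; 20 2-(triphenylphosphoranylidene)propanal
Product: 21 (E)-2-methyl-3-(ring)prop-2-enal, ring = the bis-acetonide cyclohexyl unit attached at C13 (11E)
Conditions: 20 (2 equiv), toluene, 90 °C
Reagents that add atoms: none
Why: Wittig reaction of a formyl-stabilised ylide; reversible oxaphosphetane formation favours the (E)-trisubstituted enal, and the ylide is too weakly basic to epimerise C13 or expel the C18 oxygen.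

Step 13
Reactants: 21 the enal; 22 (triphenylphosphoranylidene)acetaldehyde
Product: 23 (2E,4E)-4-methyl-5-(ring)penta-2,4-dienal (9E,11E; C8 aldehyde)
Conditions: 22 (1.3 equiv), toluene, 80 °C, followed to partial conversion
Reagents that add atoms: none
Why: Second Wittig homologation with a stabilised ylide, (E)-selective; the ylide is kept in small excess and the reaction stopped early because the product is itself an enal.

Step 14
Reactants: 24 methyl 2-methyl-3-oxopentanoate; 25 N-methoxy-N-methylpropanamide
Product: 27 6-ethyl-4-hydroxy-3,5-dimethyl-2H-pyran-2-one, via methyl 2,4-dimethyl-3,5-dioxoheptanoate 26 (not isolated)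
Conditions: NaH (1.1 equiv), THF, 0 °C; n-BuLi (1.05 equiv), 0 °C; 25, −78 to 0 °C; aq. HCl; crude in toluene, DBU, 80 °C
Reagents that add atoms: none
Why: Claisen-type acylation of the β-keto ester dianion at its more nucleophilic γ-carbon (C4 of 24) gives the 3,5-diketo ester; under DBU its C5 enol oxygen closes onto the ester to form the 4-hydroxy-2-pyranone.

Step 15
Reactants: 27 the hydroxypyranone
Product: 28 6-ethyl-2-methoxy-3,5-dimethyl-4H-pyran-4-one
Conditions: MeOTf (1.2 equiv), CH2Cl2, rt; aq. NaHCO3
Reagents that add atoms: methyl trifluoromethanesulfonate, COS(=O)(=O)C(F)(F)F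
Why: The hard methylating agent should attack the ring carbonyl oxygen, the most basic site, giving a 2-methoxy-4-hydroxypyrylium ion that loses a proton to the 2-methoxy-4-pyranone; any 4-methoxy-2-pyranone isomer would be separated here on cheap material.

Step 16
Reactants: 23 the dienal; 28 6-ethyl-2-methoxy-3,5-dimethyl-4H-pyran-4-one
Product: 31 15,16:17,18-di-O-isopropylidene-16,18-di-O-deacetylamaurone B (7E,9E,11E), via lithium aldolate 29 (not isolated), via allylic acetate 30 (not isolated)
Conditions: 28 (1.3 equiv), LiN(SiMe3)2 (1.3 equiv), THF, −78 °C; 23; Ac2O (2 equiv), −78 to 0 °C; DBU (4 equiv), rt, dark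
Reagents that add atoms: none
Why: The extended enolate of 28 (deprotonation of the 6-ethyl CH2) adds 1,2 to the dienal (vinylogous aldol); the alkoxide is acetylated in the flask, and DBU removes the acidic C7–H to expel acetate (E1cB), which should give the conjugated and more stable (7E)-alkene.

Step 17
Reactants: 31 the protected triene–pyranone
Product: 32 16,18-di-O-deacetylamaurone B (tetraol)
Conditions: p-TsOH·H2O (0.2 equiv), MeOH, rt, dark
Reagents that add atoms: none
Why: Acid-catalysed acetal exchange with methanol removes both acetonides; no carbinol carbon is allylic, so none should ionise, and the pyranone methoxy group can only exchange with the solvent's own methoxyl.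

Step 18
Reactants: 32 the tetraol
Product: 33 amaurone B
Conditions: Ac2O (3 equiv), pyridine, DMAP (cat.), CH2Cl2, 0 °C to rt, dark
Reagents that add atoms: acetic anhydride, CC(=O)OC(C)=O
Why: Acylation should discriminate the two secondary, equatorial hydroxyls on C16 and C18 from the two tertiary, axial, mutually hydrogen-bonded hydroxyls on C15 and C17, which are not expected to acylate under these conditions.

## Compound list

1 | 3-pentanone | CCC(=O)CC | starting material
2 | acetaldehyde | CC=O | starting material
3 | 5-hydroxy-4-methylhexan-3-one (diastereomer mixture) | CCC(=O)C(C)C(C)O | intermediate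
4 | (E)-4-methylhex-4-en-3-one | C/C=C(\C)C(=O)CC | intermediate
5 | (2Z,4E)-3-(tert-butyldimethylsilyloxy)-4-methylhexa-2,4-diene | C/C=C(\O[Si](C)(C)C(C)(C)C)/C(C)=C/C | intermediate
6 | methyl propiolate | C#CC(=O)OC | starting material
7 | bis(pinacolato)diboron | CC1(C)OB(OC1(C)C)B1OC(C)(C)C(C)(C)O1 | starting material
8 | methyl (E)-3-(4,4,5,5-tetramethyl-1,3,2-dioxaborolan-2-yl)prop-2-enoate | COC(=O)/C=C/B1OC(C)(C)C(C)(C)O1 | intermediate
9 | methyl (1S,2S,5R,6R)-4-(tert-butyldimethylsilyloxy)-2,3,5-trimethyl-6-(pinacolboryl)cyclohex-3-ene-1-carboxylate | COC(=O)[C@@H]1[C@H](C)C(C)=C(O[Si](C)(C)C(C)(C)C)[C@H](C)[C@H]1B2OC(C)(C)C(C)(C)O2 | intermediate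
10 | 15,16-epoxide of 9 (epoxide oxygen α, OTBS on C16 β) | COC(=O)[C@@H]1[C@H](C)[C@@]2(C)O[C@@]2(O[Si](C)(C)C(C)(C)C)[C@H](C)[C@H]1B1OC(C)(C)C(C)(C)O1 | intermediate
11 | methyl 3-(tert-butyldimethylsilyloxy)-2,3,5-trimethyl-4-oxo-6-(pinacolboryl)cyclohexane-1-carboxylate (15α-OTBS) | COC(=O)[C@@H]1[C@H](C)[C@@](C)(O[Si](C)(C)C(C)(C)C)C(=O)[C@H](C)[C@H]1B1OC(C)(C)C(C)(C)O1 | intermediate
12 | enol triflate of 11 (C16–OTf, C16=C17) | COC(=O)[C@@H]1[C@H](C)[C@@](C)(O[Si](C)(C)C(C)(C)C)C(OS(=O)(=O)C(F)(F)F)=C(C)[C@H]1B1OC(C)(C)C(C)(C)O1 | intermediate
13 | methyl 3-(tert-butyldimethylsilyloxy)-2,3,5-trimethyl-6-(pinacolboryl)cyclohex-4-ene-1-carboxylate (allylboronate) | COC(=O)[C@@H]1[C@H](C)[C@@](C)(O[Si](C)(C)C(C)(C)C)C=C(C)[C@H]1B1OC(C)(C)C(C)(C)O1 | intermediate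
14 | methyl 3-(tert-butyldimethylsilyloxy)-6-hydroxy-2,3,5-trimethylcyclohex-4-ene-1-carboxylate (18α-OH) | COC(=O)[C@@H]1[C@H](C)[C@@](C)(O[Si](C)(C)C(C)(C)C)C=C(C)[C@H]1O | intermediate
15 | methyl 3,6-dihydroxy-2,3,5-trimethylcyclohex-4-ene-1-carboxylate (15α-OH, 18α-OH) | COC(=O)[C@@H]1[C@H](C)[C@@](C)(O)C=C(C)[C@H]1O | intermediate
16 | cyclic osmate ester of 15 across C16/C17 on the α face, TMEDA-chelated hexavalent osmium | COC(=O)[C@@H]1[C@H](C)[C@@](C)(O)[C@H]2O[Os-2]3(=O)(=O)(O[C@@]2(C)[C@H]1O)[N+](C)(C)CC[N+]3(C)C | intermediate
17 | methyl 3,4,5,6-tetrahydroxy-2,3,5-trimethylcyclohexane-1-carboxylate (all four OH α) | COC(=O)[C@@H]1[C@H](C)[C@@](C)(O)[C@@H](O)[C@@](C)(O)[C@H]1O | intermediate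
18 | 15,16:17,18-di-O-isopropylidene derivative of 17 | COC(=O)[C@@H]1[C@H](C)[C@@]2(C)OC(C)(C)O[C@H]2[C@@]3(C)OC(C)(C)O[C@@H]13 | intermediate
19 | C12 aldehyde (bis-acetonide) | O=C[C@@H]1[C@H](C)[C@@]2(C)OC(C)(C)O[C@H]2[C@@]3(C)OC(C)(C)O[C@@H]13 | intermediate
20 | 2-(triphenylphosphoranylidene)propanal | CC(C=O)=P(c1ccccc1)(c1ccccc1)c1ccccc1 | starting material
21 | (E)-enal, C10 aldehyde (bis-acetonide) | O=C/C(C)=C/[C@@H]1[C@H](C)[C@@]2(C)OC(C)(C)O[C@H]2[C@@]3(C)OC(C)(C)O[C@@H]13 | intermediate
22 | (triphenylphosphoranylidene)acetaldehyde | O=CC=P(c1ccccc1)(c1ccccc1)c1ccccc1 | starting material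
23 | (2E,4E)-dienal, C8 aldehyde (bis-acetonide) | O=C/C=C/C(C)=C/[C@@H]1[C@H](C)[C@@]2(C)OC(C)(C)O[C@H]2[C@@]3(C)OC(C)(C)O[C@@H]13 | intermediate
24 | methyl 2-methyl-3-oxopentanoate | CCC(=O)C(C)C(=O)OC | starting material
25 | N-methoxy-N-methylpropanamide | CCC(=O)N(C)OC | starting material
26 | methyl 2,4-dimethyl-3,5-dioxoheptanoate | CCC(=O)C(C)C(=O)C(C)C(=O)OC | intermediate
27 | 6-ethyl-4-hydroxy-3,5-dimethyl-2H-pyran-2-one | CCC1=C(C)C(O)=C(C)C(=O)O1 | intermediate
28 | 6-ethyl-2-methoxy-3,5-dimethyl-4H-pyran-4-one | CCc1oc(OC)c(C)c(=O)c1C | intermediate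
29 | lithium C8 alkoxide of the aldol adduct of 28 and 23 (C7/C8 diastereomer mixture) | [Li+].COc1oc(C(C)C([O-])/C=C/C(C)=C/[C@@H]2[C@H](C)[C@@]3(C)OC(C)(C)O[C@H]3[C@@]4(C)OC(C)(C)O[C@@H]24)c(C)c(=O)c1C | intermediate
30 | C8 acetate of the aldol adduct (C7/C8 diastereomer mixture) | COc1oc(C(C)C(OC(C)=O)/C=C/C(C)=C/[C@@H]2[C@H](C)[C@@]3(C)OC(C)(C)O[C@H]3[C@@]4(C)OC(C)(C)O[C@@H]24)c(C)c(=O)c1C | intermediate
31 | 15,16:17,18-di-O-isopropylidene-16,18-di-O-deacetylamaurone B | COc1oc(/C(C)=C/C=C/C(C)=C/[C@@H]2[C@H](C)[C@@]3(C)OC(C)(C)O[C@H]3[C@@]4(C)OC(C)(C)O[C@@H]24)c(C)c(=O)c1C | intermediate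
32 | 16,18-di-O-deacetylamaurone B | COc1oc(/C(C)=C/C=C/C(C)=C/[C@@H]2[C@H](C)[C@@](C)(O)[C@@H](O)[C@@](C)(O)[C@H]2O)c(C)c(=O)c1C | intermediate
33 | amaurone B | COc1oc(/C(C)=C/C=C/C(C)=C/[C@@H]2[C@H](C)[C@@](C)(O)[C@@H](OC(C)=O)[C@@](C)(O)[C@H]2OC(C)=O)c(C)c(=O)c1C | target

## Step count and least certain steps

Total: 18 steps. Longest linear sequence: 15 steps (1, 2, 4–13, 16–18). The diene arm is 2 steps, the dienophile 1 step and the pyranone 2 steps. Everything from step 16 on should be handled with exclusion of light.

Step 4 (key step). Most likely to go wrong: the strongly acidic catalyst may turn the concerted addition into a stepwise Mukaiyama–Michael addition with silyl transfer or protodesilylation of the diene. The doubly terminally substituted diene and the β-substituted acrylate may also react too slowly for good endo and enantioface selection, and the facial sense rests on analogy. Fallback, from 8 back to 9, using auxiliary control with two-point binding: 8 is saponified (LiOH, aq. THF) to (E)-3-(pinacolboryl)prop-2-enoic acid F1. Via the pivaloyl mixed anhydride, F1 is joined to lithiated (R)-4-benzyloxazolidin-2-one to give the imide F2. F2 and 5 undergo the Me2AlCl-promoted Diels–Alder reaction (chelated s-cis imide, diene anti to the benzyl group) to give the adduct F3. MeOMgBr in MeOH/CH2Cl2 at 0 °C exchanges the auxiliary for the methyl ester, returning to 9.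

Step 9. Most likely to go wrong: poor facial selectivity, if hydrogen-bond delivery does not override the intrinsic preference of OsO4 for the face anti to allylic oxygens, or slow osmylation of an alkene flanked by a quaternary carbon. Fallback, from 11 back to 17, building C17–O and C16–O one at a time through the ketone:
- 11 is converted (TBSOTf, Et3N) into the C16=C17 silyl enol ether F4.
- NaBO3·4H2O frees the C18 hydroxyl to give F5.
- mCPBA, directed by that allylic hydroxyl, epoxidises the enol ether on the α face, and silyl shift gives the α-silyloxy ketone F6 with the C17 oxygen α.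
- NaBH4 should attack the ketone anti to the two axial silyloxy groups, giving the C16 α-alcohol F7.
- Bu4NF removes both silyl groups to give 17.

Step 7. Most likely to go wrong: loss of the allylic boron before it is oxidised (protodeboronation or allyl transfer to palladium), or slow oxidative addition of the hindered, tetrasubstituted triflate. Fallback, from 11 back to 15, in which boron is exchanged for oxygen before any alkene is made:
- NaBO3·4H2O converts 11 into the β-hydroxy ketone F8.
- Et3SiCl/imidazole gives the silyl ether F9.
- KN(SiMe3)2/PhNTf2 gives the enol triflate F10.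
- Pd(OAc)2, PPh3, HCO2H and Bu3N reduce it to the alkene F11.
- Bu4NF removes both silyl groups and gives 15 directly.

Step 13. Most likely to go wrong: over-homologation, because the product dienal is less hindered than the α-methyl enal that is consumed. Fallback, from 21 back to 23, through the ester oxidation level: Horner–Wadsworth–Emmons reaction of 21 with triethyl phosphonoacetate (LiCl, DBU) gives the (2E,4E)-dienoate F12, which cannot react further. i-Bu2AlH reduces it to the dienol F13, and MnO2 oxidises the allylic alcohol to 23.

Step 16. Most likely to go wrong: ionisation of the doubly allylic acetate with scrambling of the triene geometry, retro-aldol cleavage before acetylation, or incomplete control of the C7=C8 geometry in the elimination. Fallback, from 28 back to 31, forming C7=C8 by a Wittig reaction with the polarity of the partners unchanged: the lithium enolate of 28 is brominated (CBr4) to 6-(1-bromoethyl)-2-methoxy-3,5-dimethyl-4H-pyran-4-one F14. PPh3 in warm toluene gives the phosphonium bromide F15. K2CO3 in the presence of 23 generates the pyranone-stabilised ylide, which should give the (7E)-alkene 31 as stabilised secondary ylides do.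

## Further compounds

F1 | step 4 | (E)-3-(4,4,5,5-tetramethyl-1,3,2-dioxaborolan-2-yl)prop-2-enoic acid | OC(=O)/C=C/B1OC(C)(C)C(C)(C)O1
F2 | step 4 | (R)-4-benzyl-3-[(E)-3-(pinacolboryl)prop-2-enoyl]oxazolidin-2-one | O=C1OC[C@@H](Cc2ccccc2)N1C(=O)/C=C/B1OC(C)(C)C(C)(C)O1
F3 | step 4 | N-acyloxazolidinone analogue of 9 (same ring configuration, (R)-4-benzyl auxiliary) | O=C1OC[C@@H](Cc2ccccc2)N1C(=O)[C@@H]1[C@H](C)C(C)=C(O[Si](C)(C)C(C)(C)C)[C@H](C)[C@H]1B1OC(C)(C)C(C)(C)O1
F4 | step 9 | methyl 3,4-bis(tert-butyldimethylsilyloxy)-2,3,5-trimethyl-6-(pinacolboryl)cyclohex-4-ene-1-carboxylate | COC(=O)[C@@H]1[C@H](C)[C@@](C)(O[Si](C)(C)C(C)(C)C)C(O[Si](C)(C)C(C)(C)C)=C(C)[C@H]1B1OC(C)(C)C(C)(C)O1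
F5 | step 9 | methyl 3,4-bis(tert-butyldimethylsilyloxy)-6-hydroxy-2,3,5-trimethylcyclohex-4-ene-1-carboxylate | COC(=O)[C@@H]1[C@H](C)[C@@](C)(O[Si](C)(C)C(C)(C)C)C(O[Si](C)(C)C(C)(C)C)=C(C)[C@H]1O
F6 | step 9 | methyl 3,5-bis(tert-butyldimethylsilyloxy)-6-hydroxy-2,3,5-trimethyl-4-oxocyclohexane-1-carboxylate (15α, 17α, 18α oxygens) | COC(=O)[C@@H]1[C@H](C)[C@@](C)(O[Si](C)(C)C(C)(C)C)C(=O)[C@@](C)(O[Si](C)(C)C(C)(C)C)[C@H]1O
F7 | step 9 | methyl 3,5-bis(tert-butyldimethylsilyloxy)-4,6-dihydroxy-2,3,5-trimethylcyclohexane-1-carboxylate (all oxygens α) | COC(=O)[C@@H]1[C@H](C)[C@@](C)(O[Si](C)(C)C(C)(C)C)[C@@H](O)[C@@](C)(O[Si](C)(C)C(C)(C)C)[C@H]1O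
F8 | step 7 | methyl 3-(tert-butyldimethylsilyloxy)-6-hydroxy-2,3,5-trimethyl-4-oxocyclohexane-1-carboxylate | COC(=O)[C@@H]1[C@H](C)[C@@](C)(O[Si](C)(C)C(C)(C)C)C(=O)[C@H](C)[C@H]1O
F9 | step 7 | methyl 3-(tert-butyldimethylsilyloxy)-2,3,5-trimethyl-4-oxo-6-(triethylsilyloxy)cyclohexane-1-carboxylate | COC(=O)[C@@H]1[C@H](C)[C@@](C)(O[Si](C)(C)C(C)(C)C)C(=O)[C@H](C)[C@H]1O[Si](CC)(CC)CC
F10 | step 7 | enol triflate of F9 (C16–OTf, C16=C17) | COC(=O)[C@@H]1[C@H](C)[C@@](C)(O[Si](C)(C)C(C)(C)C)C(OS(=O)(=O)C(F)(F)F)=C(C)[C@H]1O[Si](CC)(CC)CC
F11 | step 7 | methyl 3-(tert-butyldimethylsilyloxy)-2,3,5-trimethyl-6-(triethylsilyloxy)cyclohex-4-ene-1-carboxylate | COC(=O)[C@@H]1[C@H](C)[C@@](C)(O[Si](C)(C)C(C)(C)C)C=C(C)[C@H]1O[Si](CC)(CC)CC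
F12 | step 13 | ethyl (2E,4E)-4-methyl-5-(bis-acetonide ring)penta-2,4-dienoate | CCOC(=O)/C=C/C(C)=C/[C@@H]1[C@H](C)[C@@]2(C)OC(C)(C)O[C@H]2[C@@]3(C)OC(C)(C)O[C@@H]13
F13 | step 13 | (2E,4E)-4-methyl-5-(bis-acetonide ring)penta-2,4-dien-1-ol | OC/C=C/C(C)=C/[C@@H]1[C@H](C)[C@@]2(C)OC(C)(C)O[C@H]2[C@@]3(C)OC(C)(C)O[C@@H]13
F14 | step 16 | 6-(1-bromoethyl)-2-methoxy-3,5-dimethyl-4H-pyran-4-one (racemic) | CC(Br)c1oc(OC)c(C)c(=O)c1C
F15 | step 16 | [1-(6-methoxy-3,5-dimethyl-4-oxo-4H-pyran-2-yl)ethyl]triphenylphosphonium bromide | CC(c1oc(OC)c(C)c(=O)c1C)[P+](c1ccccc1)(c1ccccc1)c1ccccc1.[Br-]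
A1 | alternative 1 | 8-[(tert-butyldimethylsilyloxy)methyl]-1,5,7-trimethyl-2,3-dioxabicyclo[2.2.2]oct-5-ene (endoperoxide bridging C15 and C18) | CC(C)(C)[Si](C)(C)OC[C@@H]1[C@H](C)[C@]2(C)C=C(C)[C@H]1OO2
A2 | alternative 1 | 5-[(tert-butyldimethylsilyloxy)methyl]-1,3,6-trimethylcyclohexa-1,3-diene (C13 and C14 substituents cis) | CC(C)(C)[Si](C)(C)OC[C@@H]1[C@H](C)C(C)=CC(C)=C1
A3 | alternative 2 | methyl (E)-3-[2-hydroxy-3,5,6-trimethyl-3,4,5-tris(triethylsilyloxy)cyclohexyl]-2-methylprop-2-enoate | COC(=O)/C(C)=C/[C@@H]1[C@H](C)[C@@](C)(O[Si](CC)(CC)CC)[C@@H](O[Si](CC)(CC)CC)[C@@](C)(O[Si](CC)(CC)CC)[C@H]1O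
A4 | alternative 2 | methyl (E)-2,5,6,8-tetramethyl-9-oxo-6,7,8-tris(triethylsilyloxy)non-2-enoate | COC(=O)/C(C)=C/C[C@H](C)[C@@](C)(O[Si](CC)(CC)CC)[C@@H](O[Si](CC)(CC)CC)[C@@](C)(O[Si](CC)(CC)CC)C=O
A5 | alternative 3 | 4-hydroxy-3,5-dimethyl-6-trienyl-2H-pyran-2-one carrying the silyl-protected core | O=C1OC(/C(C)=C/C=C/C(C)=C/[C@@H]2[C@H](C)[C@@](C)(O[Si](C)(C)C)[C@@H](O[Si](C)(C)C(C)(C)C)[C@@](C)(O[Si](C)(C)C)[C@H]2O[Si](C)(C)C(C)(C)C)=C(C)C(O)=C1C
A6 | alternative 3 | (2E,4E,6E)-2,6-dimethyl-7-(silyl-protected core)hepta-2,4,6-trienoyl imidazolide | O=C(n1ccnc1)/C(C)=C/C=C/C(C)=C/[C@@H]2[C@H](C)[C@@](C)(O[Si](C)(C)C)[C@@H](O[Si](C)(C)C(C)(C)C)[C@@](C)(O[Si](C)(C)C)[C@H]2O[Si](C)(C)C(C)(C)C
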